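The runs were generated by integration with made-up constants.

| setting | midnight | spring | flask |
|---|---|---|---|
| L | 0.10 M | 0.10 M | 0.10 M |
| G | 0.10 M | 0.15 M | 0.100 M |
| remark | the very flask that is asked about, followed so far | run made earlier |  |
| time |  |  | 50 min |

| run | time / min | D / % | X / % |
|---|---|---|---|
| midnight | 0.833 | 0.2 | 0.3 |
| midnight | 2.00 | 0.2 | 0.3 |
| midnight | 4.00 | 1.4 | 0 |
| midnight | 6.00 | 3.2 | 0 |
| spring | 5.00 | 6.6 | 0 |
| spring | 10.0 | 11.0 | 2.1 |
| spring | 15.0 | 14.0 | 3.5 |
| spring | 20.0 | 14.5 | 5.7 |

(readings scatter by 0.5 percentage points)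

* the moment within 50 min at which there is most D
* the amount of D, in percent of the L charged, at that time

Start with the easy slope: in the spring run D stands at 6.6 % after 5.00 min, so D is made at 0.0132 min⁻¹ as a fraction of the L charged. How does that carry to the midnight flask? Scaled by c(G), from 0.15 M to 0.100 M, it gives 0.00880 min⁻¹, and the last two midnight readings show 0.00900 min⁻¹, so take making as first order in c(G).

Where does D peak? In the spring run it goes from 14.0 % to 14.5 %, a step of 0.5 percentage points against a scatter of 0.5 points, so read this as a passing maximum, where loss has caught up with making. Define the filling time τ as the level where D peaks over the early rate at which it is made: τ = 11.0 min. Assume τ does not change with c(G). The midnight flask then tops out near τ times its making rate, 9.67 %.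

When? The spring run flattens by 20.0 min, close to 2 τ, which is 22.0 min, so expect the peak there.

The forecast says 14.5 % at 40 min, with “D at 0.10 M G climbs slowly”; my reckoning is lower and earlier.

The flask gives 9.34 % at 21.0 min.

    L + G ⇌ Q (K = 140 L mol⁻¹, k = 0.00340 L mol⁻¹ s⁻¹)
    G + Q → D (k = 0.0380 L mol⁻¹ s⁻¹)
    Q ⇌ Z (K = 2.70, k = 2.70 × 10⁻⁵ s⁻¹)
    D ⇌ X (K = 7.00, k = 5.10 × 10⁻⁴ s⁻¹)
    D → J (k = 9.60 × 10⁻⁴ s⁻¹)

The step from D to J has a half-life of 12 min, short against the 50 min allowed. Read back, this flask's peak over the scaled early making rate gives 10.6 min, beside the τ of 11.0 min reckoned from the spring run. For the neighbour flask charged with 0.060 M of G, τ and the scaled spring slope give 5.81 %, and that flask peaks at 5.21 %.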